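A protonated nucleophile cannot attack the electrophile: the first step has the free nucleophile on its left. So how much nucleophile does the acid set free take out of play?

| flask | electrophile | nucleophile | free base | time |
|---|---|---|---|---|
| Saturday's | 0.24 M | 0.264 M | 0.720 M | 10 d |
| Wednesday's | 0.24 M | 0.264 M | 1.10 M | 10 d |

    electrophile + nucleophile → acid set free + target (k1 = 0.0036 M⁻¹ min⁻¹)
    nucleophile + acid set free ⇌ protonated nucleophile, settled at all times (K2 = 600 M⁻¹)
    acid set free + free base ⇌ salt of the base, settled at all times (K3 = 9000 M⁻¹)
    free base ⇌ dormant form (K4 = 0.32, k4 = 2.2 × 10⁻⁴ min⁻¹)
    crystals ⇌ target, rate k5*(cs5 - [target]) while solid is left; crystals form when [target] > cs5 (cs5 = 0.12 M, k5 = 0.014 min⁻¹)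
    acid set free + target → side product (k6 = 0.0050 M⁻¹ min⁻¹)

* part of the electrophile that has reacted at the end, Saturday's
* part of the electrophile that has reacted at the end, Wednesday's
* what raising the concentration of free base from its lowest to its highest value here does to the part of the electrophile that has reacted (changes below 5 percentage points count as none) (it rises / it falls / no change)

Where does the acid go? On Saturday's, to the free base: equilibrium constant times charge is 6500 for the free base against 160 for the nucleophile.

But doesn't the free base drain away to the dormant form? Partly. On Saturday's that exchange has a relaxation half-life of 0.530 d, short against 10 d, so I keep it at balance, with dormant over free base at 0.32. After a full run's acid, I then reckon Saturday's at 0.364 M of free base beside 0.24 M of salt of the base.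

What does that leave free? Dividing the two fast balances gives the parked share, [protonated nucleophile]/[nucleophile], equal to [salt of the base]/[free base] times the ratio of the binding constants, 0.0667. For Saturday's it is 4.40 %, and for Wednesday's 2.46 %.

So what is the yield? The share is small, so I count the nucleophile as free and run plain second order, with rate constant times time 51.8 M⁻¹ and a nucleophile surplus of 0.0240 M. Saturday's gives 96.5 %, and Wednesday's, with the same two charges, 96.5 %.

And the extra free base? The two shares differ by 1.94 % of the free nucleophile, so I expect no change.

The forecast differs from my figures: it gives 96.3 % for Saturday's and 96.4 % for Wednesday's, with no change, since “The free base binds acid far more strongly than the nucleophile does”.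

The simulation gives 96.2 % for Saturday's and 96.3 % for Wednesday's, a difference of 0.085 percentage points: no change.

Saturday's ends with protonated over free nucleophile at 4.11 %, against the parked share of 4.40 %. The neighbouring flask is Saturday's with 0.16 M of nucleophile, 0.667 equiv. Scaling the share to the acid this charge can release gives 2.51 %, and the flask's end ratio reads 2.49 %. The same 51.8 M⁻¹ with a nucleophile deficit gives 66.3 %, and the neighbouring flask reaches 66.3 %. In the neighbouring flask the nucleophile is the limiting reagent, with 0.57 % of its charge left at 10.0 d.

(Its constants come from no measurement; the result is computed.)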